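Z makes up 9.09% of the Q and Z together charged to the flask, and I read D as coming from Z.

| flask | Q | Z | J | remark | time |
|---|---|---|---|---|---|
| dawn | 0.037 M | 0.050 equiv | 7.4 mM | run made earlier |  |
| dusk | 0.037 M | 0.075 equiv | 7.4 mM | run made earlier |  |
| flask | 0.037 M | 0.100 equiv | 7.40 mM |  | 4.0 d |

| run | time / d | D / % | G / % |
|---|---|---|---|
| dawn | 0.208 | 6.7 | 19.1 |
| dawn | 0.417 | 9.6 | 30.4 |
| dawn | 1.04 | 8.2 | 47.2 |
| dawn | 2.50 | 11.6 | 56.4 |
| dusk | 0.208 | 7.4 | 19.0 |
| dusk | 0.417 | 9.4 | 28.1 |
| dusk | 1.04 | 11.6 | 46.2 |
| dusk | 2.50 | 13.2 | 56.5 |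

(readings scatter by 1 percentage point)

- what was read earlier has a scatter of 1 percentage point, one standard deviation

- share of D in D plus G at 20 min
- share of D in D plus G at 4.0 d
- which of D and G there is more of at 4.0 d

The puzzle stands in the dawn run: its whole Z charge is 4.76%, yet at 0.208 d it holds 6.7% D, more than that charge. This clears up if Z turns to D in a burst before the first reading while Q slowly feeds the same path. The D above the Z charge at 0.417 d, averaged over both runs with dusk's charge of 6.98%, gives a feed of 0.0871 d⁻¹ as a fraction of the charge, and G at 0.208 d gives a climb of 0.916 d⁻¹. Z charge over climb gives 0.0993 d; putting that back, so that D gains its feed meanwhile, gives 0.109 d, and this I carry: the crossing time, the moment at which G catches D.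

So 20 min comes earlier than the crossing, G stands near 1.27%, and the share of D is 87.7% if Z has wholly reacted, lower if not. Adding to the flask's Z charge the excess both runs show at 2.50 d, I expect D near 15.6% late and, with G taken at the dusk reading of 56.5%, a share near 21.6%, with G leading.

The forecast, lower than my early mark, gives 31% at 20 min, 20% at 4.0 d and G ahead, calling its early value “uncertain because it is extrapolated”.

The flask gives 74.0% at 20 min and 24.1% at 4.0 d, with G at 54.7% against D at 17.3%; G catches D at 0.111 d, and Z's half-life into D, 0.42 h, is longer than 20 min. Q ⇌ Z (K = 0.200, k = 7.90 × 10⁻⁵ min⁻¹); Q ⇌ G (K = 8.20, k = 7.55 × 10⁻⁴ min⁻¹); Z → D (k = 0.0272 min⁻¹); Q + G → X (k = 0.00118 M⁻¹ min⁻¹); Q + J → L (k = 0.122 M⁻¹ min⁻¹)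

A neighbouring flask with 0.0092 M of Q keeps the equivalents of Z, so its Z charge is again 9.09% of its Q and Z together. Taking the climb and the feed, in percent of the charge, as unchanged there, the same reckoning gives the same crossing time, 0.109 d, and 20 min again comes earlier. In that neighbouring flask the share at 20 min reads 74.0%, and at 4.0 d it reads 28.3%.

All runs are simulated for an exercise; noise was put on by code.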